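## Structural features

Diplotrin A (16) is an achiral 3‑methoxyflavone: a benzo‑fused 4‑pyranone (ring A fused to ring C through C4a–C8a) joined by the single bond C2–C1' to a tetrasubstituted benzene (ring B). It has no stereocentre, so no stereocentres stand next to each other and the whole problem is one of regiochemistry. Ring A carries methoxy groups on the neighbouring carbons C7 and C8, the latter next to C8a and hence to O1, and ring C carries a third methoxy group on C3 beside the C4 carbonyl. Ring B carries free hydroxyls at C2' and C5' and a methoxy group at C4'; the two hydroxyls are para to each other, so ring B is a hydroquinone that air, base or any oxidant turns into the p‑quinone, and it must stay masked until the last step. The 4‑pyranone is a doubly vinylogous ester that hydroxide or amines open at C2, and the C2–C1' bond is flanked by the C3 methoxy group and the C2' oxygen. The real difficulty is to place six oxygen substituents, four methylated and two free, without ambiguity and without late, unselective methylation or demethylation. The feature exploited is that O1, C2, C3 with its oxygen, C4, C4a, C8a and the oxygenated C8 form the skeleton of 5‑hydroxy‑2‑(hydroxymethyl)‑4‑pyranone, whose side‑chain carbon (the future C8) is vinylogously acidic through C8a=C4a–C4=O; ring A can therefore be closed last between C8 and an ester carbon (the future C7) tethered to C4a, the C7 oxygen arriving as the ester carbonyl.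

## Logic of the disconnections

**16 ⇒ 15.** The two O–CH2Ph bonds at O2' and O5' are cut first. The hydroquinone of 16 would not survive bases, oxidants or palladium couplings, so both phenols are carried as benzyl ethers and released by a neutral, reducing operation. The gain is that every earlier intermediate is a robust polyether. The demand is that the benzyl ethers survive an aryllithium, a lithium amide and a quinone oxidant, and that their removal spares the C2=C3 bond and the four methyl ethers.

**15 ⇒ 14.** The O7–CH3 bond is cut. The C7 oxygen is the only one that does not come from a starting material already in place; it arises from an ester carbonyl and appears as a free hydroxyl. In 14 it is the only free hydroxyl, so methylation needs no selectivity.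

**14 ⇒ 13.** Two hydrogens are added back across C5–C6. This exposes ring A of 13 as a cyclic, doubly vinylogous β‑dicarbonyl system, the natural product of an ester condensation. The forward step must remove two hydrogens from 13 without touching the electron‑rich ring B or its benzyl ethers.

**13 ⇒ 12.** The C7–C8 bond is cut, opening ring A. C8 becomes the methoxymethyl carbon on C8a and C7 the carbonyl carbon of an ethyl ester on a two‑carbon tether at C4a. The gain is large: a bicyclic, trioxygenated ring A is reduced to a monocyclic pyranone with two simple side chains. The demand is that base generates the anion at C8 and not a productive anion elsewhere, and that C8 attacks the ester intramolecularly.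

**12 ⇒ 6 + 11 (from 9 through 10).** The C2–C1' bond is cut between an electrophilic pyranone carbon (a vinylogous acyl bromide in 6) and a nucleophilic ring‑B carbon (the arylzinc 11). This separates the two halves of the molecule and makes the route convergent. The forward coupling must tolerate the ester of 6 and accept an ortho‑benzyloxy nucleophile; an organozinc under neutral conditions meets both points.

**6 ⇒ 4 + 5.** The C4a–C5 bond is cut between the pyranone carbon α to the carbonyl and the three‑carbon ester chain, which is available as the zinc homoenolate 5. The forward coupling must take place at the iodide of 4 and leave its bromide for the next coupling.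

**4 ⇒ 3 ⇒ 2 ⇒ 1.** The C–I bond, the two O–CH3 bonds and the C–Br bond are removed in turn. In 1 the free enolic hydroxyl directs the first halogen to the neighbouring ring CH (the future C2). After both hydroxyls are methylated only one ring CH is left (the future C4a), so the second halogenation has only one site available. The demand is that the double methylation does not displace the activated bromide.

**9 ⇒ 8 ⇒ 7.** The C–Br bond and the two benzyl ether bonds of the ring‑B partner are removed. In 8 the position para to the methoxy group and ortho to a benzyloxy group is the most activated open site, which is exactly C1'. The forward bromination must be stopped at one equivalent.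

## Other disconnections considered

**Alternative 1:** The cut takes C2 out as a one‑carbon unit, breaking C1'–C2 and C2–C3. Ring B would come from the aryl iodide A1 (1,4‑bis(benzyloxy)‑2‑iodo‑5‑methoxybenzene, one iodination away from 8), C2 from carbon monoxide A2, and ring A with C3 and C4 from the α‑methoxy ketone A3 (1‑[3,4‑dimethoxy‑2‑(methoxymethoxy)phenyl]‑2‑methoxyethan‑1‑one).
- Forward key step: zerovalent palladium from Pd(dba)2 and a bisphosphine would insert into A1 and take up A2 to give an aroylpalladium species. This would acylate A3 after soft enolization with MgCl2 and Et3N, giving the 2‑methoxy‑1,3‑diketone A4 without closing a ring. Acid would then remove the methoxymethyl group and cyclodehydrate A4 to 15, one hydrogenolysis from 16.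
- In its favour: it is convergent, ring A is aromatic from the start so no dehydrogenation is needed, and every oxygen is fixed by the two arene partners. The endgame is two steps against three. Even with a short preparation of A1 and A3 the sequence should be shorter than eleven steps, so on step economy this alternative is the better plan.
- Against it here: carbonylative α‑arylation is best established for simple aryl alkyl ketones. A3 carries an α‑alkoxy group that makes the enolate more hindered and offers a second chelation mode. A4 is more acidic than A3 and can be acylated a second time or on oxygen. A1 is an electron‑rich, ortho‑substituted iodide, and the gas must be dosed with care.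
- Comparison: on regiochemical security the two plans are equal. On mechanism both hinge on C‑acylation of one selectively formed enolate; the chosen plan does this intramolecularly, where only the intended electrophile is within reach, while the alternative has to win an intermolecular competition.

**Alternative 2:** The cut breaks C1'–C2' and C5'–C6', so ring B is built on a finished chromone. The partners would be the alkyne A5 (2‑ethynyl‑3,7,8‑trimethoxy‑4H‑chromen‑4‑one) and the silyloxyfuran A6 (tert‑butyl[(4‑methoxyfuran‑2‑yl)oxy]dimethylsilane).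
- Forward key step: a Diels–Alder addition would join the unsubstituted, nucleophilic furan carbon to the alkyne terminus and the silyloxy‑bearing carbon to the inner alkyne carbon, giving the oxanorbornadiene A7. Opening of its oxygen bridge at the ketal carbon and tautomerization would give the aromatic mono‑silyl ether A8 (2'‑O‑TBS 16). Fluoride would then release 16.
- In its favour: one operation builds ring B with its full oxygen pattern and differentiates O2' (silylated), O5' (free) and O4' (methylated), with regiochemistry set by polarity matching. The sequence is redox‑neutral and needs no benzyl ethers. The endgame is one step; on both points this alternative is better than the chosen plan, which needs a dehydrogenation and three steps after its key step.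
- Against it here: the alkyne of A5 is activated only through the vinylogous carbonyl, and A6 is a moisture‑sensitive silyl ketene acetal of the tetronate type that may add in a conjugate sense without closing the ring. A5 itself requires a full synthesis of rings A and C plus installation of the ethynyl group, so the total count is unlikely to fall below that of the chosen plan. A8 and 16 are both oxidizable hydroquinone derivatives that appear with no protection on O5'.
- Comparison: both plans obtain ring oxygen from a small oxygen heterocycle, so structurally they are equals in concept. Mechanistically the cycloaddition is the more elegant step but the less predictable one, while the chosen ring closure has only one reachable mode.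

**Alternative 3:** The cut breaks C4a–C4, C4–C3 and O1–C2, so ring C is made from the iodophenol A9 (6‑iodo‑2,3‑dimethoxyphenol), carbon monoxide A2 as C4, and the arylacetylene A10 (1,4‑bis(benzyloxy)‑2‑ethynyl‑5‑methoxybenzene, two steps from 9).
- Forward key step: under PdCl2(PPh3)2 and Et2NH the arylpalladium species from A9 would take up A2, couple with A10 and cyclize through the phenol oxygen onto the alkyne to give the flavone A11 (2‑[2,5‑bis(benzyloxy)‑4‑methoxyphenyl]‑7,8‑dimethoxy‑4H‑chromen‑4‑one).
- In its favour: it forms three bonds and a ring from three simple components; in bond‑forming power per step it is clearly better than the chosen key step. Ring A is aromatic from the start and its oxygen pattern is fixed by A9.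
- Against it here: A11 has no oxygen at C3. The 3‑methoxy group would have to be added afterwards by C3 hydroxylation to the flavonol A12 (2‑[2,5‑bis(benzyloxy)‑4‑methoxyphenyl]‑3‑hydroxy‑7,8‑dimethoxy‑4H‑chromen‑4‑one) and methylation to 15, an oxidation next to two electron‑rich rings. The cyclization can proceed in a six‑membered (endo) or a five‑membered (exo) sense and only the former gives A11. The hydroxyl of A9 is flanked on both sides, and A9 needs an ortho‑selective iodination in which the para position competes.
- Comparison: with the preparation of A9 and A10, the key step, two steps for the C3 oxygen and the hydrogenolysis, the count should be about equal to the chosen plan. The chosen plan has the structural advantage that the C3 oxygen is present from the first step; the alternative has the advantage of convergence.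

Key step: step 8

Remark on the chemistry: 5 is used as its commercial THF solution; 13 is written as the C7 enol, the tautomer expected to predominate because it extends conjugation to the C4 carbonyl. Flavone locants (O1 to C8a, primed for ring B) are used for 12–16, while the monocyclic pyranones 2–6 are named by their own locants.

## Steps

Step 1
Reactants: 1 kojic acid (5‑hydroxy‑2‑(hydroxymethyl)‑4H‑pyran‑4‑one)
Product: 2 2‑bromo‑3‑hydroxy‑6‑(hydroxymethyl)‑4H‑pyran‑4‑one
Conditions: NBS (1.05 equiv), THF–H2O, 0 °C → rt, dark
Reagents that add atoms: N‑bromosuccinimide, O=C1CCC(=O)N1Br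
Why: Electrophilic bromination of an enol; the free hydroxyl makes the adjacent ring CH (also α to the ring oxygen) the most nucleophilic carbon, while the other ring CH is not activated, so monobromination at that site should be clean.

Step 2
Reactants: 2 2‑bromo‑3‑hydroxy‑6‑(hydroxymethyl)‑4H‑pyran‑4‑one
Product: 3 2‑bromo‑3‑methoxy‑6‑(methoxymethyl)‑4H‑pyran‑4‑one
Conditions: MeI (8 equiv), Ag2O (3 equiv), DMF, rt, dark
Reagents that add atoms: iodomethane, CI
Why: Ag2O‑mediated Williamson etherification (Purdie methylation) should methylate the acidic enolic hydroxyl and the primary alcohol in one operation; no free alkoxide is present, so the vinylogous acyl bromide should not be displaced.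

Step 3
Reactants: 3 2‑bromo‑3‑methoxy‑6‑(methoxymethyl)‑4H‑pyran‑4‑one
Product: 4 2‑bromo‑5‑iodo‑3‑methoxy‑6‑(methoxymethyl)‑4H‑pyran‑4‑one
Conditions: NIS (1.2 equiv), CF3CO2H–MeCN, rt → 50 °C
Reagents that add atoms: N‑iodosuccinimide, O=C1CCC(=O)N1I
Why: Electrophilic iodination at the α‑carbon of the vinylogous ester (the β‑carbon of the ring enol ether), which is the only ring position still bearing hydrogen; acid activates NIS, and the bromide and the ethers are inert to it.

Step 4
Reactants: 4 2‑bromo‑5‑iodo‑3‑methoxy‑6‑(methoxymethyl)‑4H‑pyran‑4‑one; 5 3‑ethoxy‑3‑oxopropylzinc bromide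
Product: 6 ethyl 3‑[6‑bromo‑5‑methoxy‑2‑(methoxymethyl)‑4‑oxo‑4H‑pyran‑3‑yl]propanoate
Conditions: 5 (1.2 equiv, 0.5 M in THF), PdCl2[P(o‑tolyl)3]2 (5 mol %), THF–DMA, rt → 40 °C
Reagents that add atoms: none
Why: Negishi coupling of a zinc homoenolate; zerovalent palladium should insert into the weaker C–I bond faster than into the C–Br bond, the ester‑chelated alkylzinc does not attack the pyranone carbonyl, and the bulky phosphine favours reductive elimination over β‑hydride elimination. Limiting the zinc reagent and the temperature keeps the bromide for step 7.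

Step 5
Reactants: 7 2‑methoxyhydroquinone (2‑methoxybenzene‑1,4‑diol)
Product: 8 1,4‑bis(benzyloxy)‑2‑methoxybenzene
Conditions: BnBr (2.4 equiv), K2CO3 (3 equiv), DMF, N2, rt → 50 °C
Reagents that add atoms: benzyl bromide, BrCc1ccccc1
Why: Williamson etherification of both phenols; exclusion of air prevents oxidation of the hydroquinone anion before it is alkylated.

Step 6
Reactants: 8 1,4‑bis(benzyloxy)‑2‑methoxybenzene
Product: 9 1,4‑bis(benzyloxy)‑2‑bromo‑5‑methoxybenzene
Conditions: NBS (1.0 equiv), MeCN, 0 °C → rt
Reagents that add atoms: N‑bromosuccinimide, O=C1CCC(=O)N1Br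
Why: Electrophilic aromatic bromination; the position para to the methoxy group and ortho to a benzyloxy group is activated by two oxygens and unhindered, whereas the position between two oxygens is hindered and the third open position is activated by one oxygen only.

Step 7
Reactants: 9 1,4‑bis(benzyloxy)‑2‑bromo‑5‑methoxybenzene; 6 ethyl 3‑[6‑bromo‑5‑methoxy‑2‑(methoxymethyl)‑4‑oxo‑4H‑pyran‑3‑yl]propanoate
Product: 12 ethyl 3‑{6‑[2,5‑bis(benzyloxy)‑4‑methoxyphenyl]‑5‑methoxy‑2‑(methoxymethyl)‑4‑oxo‑4H‑pyran‑3‑yl}propanoate, via aryllithium 10 (not isolated), via arylzinc chloride 11 (not isolated)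
Conditions: 9 (1.25 equiv), n‑BuLi (1.2 equiv), THF, −78 °C; ZnCl2 (1.3 equiv), −78 °C → rt; then 6 (1.0 equiv), Pd2(dba)3 (2 mol %), SPhos (8 mol %), THF, rt → 50 °C
Reagents that add atoms: none
Why: Bromine–lithium exchange, transmetalation to zinc and Negishi coupling; the vinylogous acyl bromide of 6 should undergo fast oxidative addition, and the arylzinc halide tolerates the ethyl ester and the pyranone carbonyl, so no aqueous base comes near either. The bulky biarylphosphine accommodates the ortho‑benzyloxy group.

Step 8
Reactants: 12 ethyl 3‑{6‑[2,5‑bis(benzyloxy)‑4‑methoxyphenyl]‑5‑methoxy‑2‑(methoxymethyl)‑4‑oxo‑4H‑pyran‑3‑yl}propanoate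
Product: 13 2‑[2,5‑bis(benzyloxy)‑4‑methoxyphenyl]‑7‑hydroxy‑3,8‑dimethoxy‑5,6‑dihydro‑4H‑chromen‑4‑one (enol form of the C7 ketone)
Conditions: LiN(SiMe3)2 (2.5 equiv), THF (0.02 M), −78 → 0 °C; then AcOH
Reagents that add atoms: none
Why: The amide base removes a proton from the methoxymethyl carbon, which is acidified vinylogously through C8a=C4a and the C4 carbonyl, giving an extended lithium dienolate; its exocyclic carbon C8 adds to the ester carbonyl C7 held on C4a, and loss of ethoxide forms the C7–C8 bond. The closest known reaction type is the Dieckmann (intramolecular Claisen) condensation run through lateral deprotonation of a 2‑alkyl‑4‑pyranone. Ring A closes in a 6‑(enolendo)‑exo‑trig mode: the enolate C8=C8a bond lies inside the new six‑membered ring and the ester C=O outside it. No stereocentre is created, because C8 ends as an sp2 carbon of the enol. The selectivity needed is site selectivity of enolization and of C–C bond formation: the ester α‑anion forms reversibly but can reach neither the ring carbonyl nor a β‑carbon of the pyranone without closing a four‑membered ring or a bridgehead alkene; the other side of the pyranone carries an aryl and a methoxy group, so no second lateral site exists; and the dienolate can use only C8, since attack through C4a would again need a four‑membered ring. The product is a doubly vinylogous acid that the second equivalent of base deprotonates at once, which pulls the equilibrium forward and shields the product, while high dilution suppresses intermolecular Claisen condensation. Acidic quench should return 13 as the conjugated enol.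

Step 9
Reactants: 13 2‑[2,5‑bis(benzyloxy)‑4‑methoxyphenyl]‑7‑hydroxy‑3,8‑dimethoxy‑5,6‑dihydro‑4H‑chromen‑4‑one
Product: 14 2‑[2,5‑bis(benzyloxy)‑4‑methoxyphenyl]‑7‑hydroxy‑3,8‑dimethoxy‑4H‑chromen‑4‑one
Conditions: DDQ (1.1 equiv), 1,4‑dioxane, rt
Reagents that add atoms: none
Why: Quinone dehydrogenation by hydride abstraction from C6 of the electron‑rich dienol and loss of the C5 proton; aromatization of ring A drives it, and benzyl aryl ethers, unlike p‑methoxybenzyl ethers, should be inert to DDQ at room temperature.

Step 10
Reactants: 14 2‑[2,5‑bis(benzyloxy)‑4‑methoxyphenyl]‑7‑hydroxy‑3,8‑dimethoxy‑4H‑chromen‑4‑one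
Product: 15 2‑[2,5‑bis(benzyloxy)‑4‑methoxyphenyl]‑3,7,8‑trimethoxy‑4H‑chromen‑4‑one
Conditions: MeI (3 equiv), K2CO3 (2 equiv), acetone, reflux
Reagents that add atoms: iodomethane, CI
Why: Williamson methylation of the only free hydroxyl, the C7 phenol, which is acidified through C4a by the C4 carbonyl.

Step 11
Reactants: 15 2‑[2,5‑bis(benzyloxy)‑4‑methoxyphenyl]‑3,7,8‑trimethoxy‑4H‑chromen‑4‑one
Product: 16 diplotrin A, 2‑(2,5‑dihydroxy‑4‑methoxyphenyl)‑3,7,8‑trimethoxy‑4H‑chromen‑4‑one
Conditions: H2 (1 atm), 10% Pd/C, EtOAc–MeOH, rt; filtration and concentration under argon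
Reagents that add atoms: none
Why: Hydrogenolysis of the two benzyl aryl ethers under neutral, reducing conditions releases the hydroquinone without exposing it to base or oxidant; the tetrasubstituted vinylogous‑ester C2=C3 bond and the aryl methyl ethers should not be reduced.

## Compound list

1 | kojic acid (5‑hydroxy‑2‑(hydroxymethyl)‑4H‑pyran‑4‑one) | OCc1cc(=O)c(O)co1 | starting material
2 | 2‑bromo‑3‑hydroxy‑6‑(hydroxymethyl)‑4H‑pyran‑4‑one | OCc1cc(=O)c(O)c(Br)o1 | intermediate
3 | 2‑bromo‑3‑methoxy‑6‑(methoxymethyl)‑4H‑pyran‑4‑one | COCc1cc(=O)c(OC)c(Br)o1 | intermediate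
4 | 2‑bromo‑5‑iodo‑3‑methoxy‑6‑(methoxymethyl)‑4H‑pyran‑4‑one | COCc1oc(Br)c(OC)c(=O)c1I | intermediate
5 | 3‑ethoxy‑3‑oxopropylzinc bromide | CCOC(=O)CC[Zn]Br | starting material
6 | ethyl 3‑[6‑bromo‑5‑methoxy‑2‑(methoxymethyl)‑4‑oxo‑4H‑pyran‑3‑yl]propanoate | CCOC(=O)CCc1c(COC)oc(Br)c(OC)c1=O | intermediate
7 | 2‑methoxyhydroquinone (2‑methoxybenzene‑1,4‑diol) | COc1cc(O)ccc1O | starting material
8 | 1,4‑bis(benzyloxy)‑2‑methoxybenzene | COc1cc(OCc2ccccc2)ccc1OCc1ccccc1 | intermediate
9 | 1,4‑bis(benzyloxy)‑2‑bromo‑5‑methoxybenzene | COc1cc(OCc2ccccc2)c(Br)cc1OCc1ccccc1 | intermediate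
10 | [2,5‑bis(benzyloxy)‑4‑methoxyphenyl]lithium | [Li]c1cc(OCc2ccccc2)c(OC)cc1OCc1ccccc1 | intermediate
11 | [2,5‑bis(benzyloxy)‑4‑methoxyphenyl]zinc chloride | Cl[Zn]c1cc(OCc2ccccc2)c(OC)cc1OCc1ccccc1 | intermediate
12 | ethyl 3‑{6‑[2,5‑bis(benzyloxy)‑4‑methoxyphenyl]‑5‑methoxy‑2‑(methoxymethyl)‑4‑oxo‑4H‑pyran‑3‑yl}propanoate | CCOC(=O)CCc1c(COC)oc(-c2cc(OCc3ccccc3)c(OC)cc2OCc2ccccc2)c(OC)c1=O | intermediate
13 | 2‑[2,5‑bis(benzyloxy)‑4‑methoxyphenyl]‑7‑hydroxy‑3,8‑dimethoxy‑5,6‑dihydro‑4H‑chromen‑4‑one | COC1=C(O)CCc2c1oc(-c1cc(OCc3ccccc3)c(OC)cc1OCc1ccccc1)c(OC)c2=O | intermediate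
14 | 2‑[2,5‑bis(benzyloxy)‑4‑methoxyphenyl]‑7‑hydroxy‑3,8‑dimethoxy‑4H‑chromen‑4‑one | COc1c(O)ccc2c1oc(-c1cc(OCc3ccccc3)c(OC)cc1OCc1ccccc1)c(OC)c2=O | intermediate
15 | 2‑[2,5‑bis(benzyloxy)‑4‑methoxyphenyl]‑3,7,8‑trimethoxy‑4H‑chromen‑4‑one | COc1ccc2c(c1OC)oc(-c1cc(OCc3ccccc3)c(OC)cc1OCc1ccccc1)c(OC)c2=O | intermediate
16 | diplotrin A, 2‑(2,5‑dihydroxy‑4‑methoxyphenyl)‑3,7,8‑trimethoxy‑4H‑chromen‑4‑one | COc1cc(O)c(-c2oc3c(OC)c(OC)ccc3c(=O)c2OC)cc1O | target

## Step count and least certain steps

Total: 11 steps. Longest linear sequence: 9 steps (steps 1, 2, 3, 4, 7, 8, 9, 10, 11, from 1 to 16); the ring‑B branch (steps 5 and 6) joins at step 7.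

**Step 8 (key step).** The most likely failure is enolization at the wrong site followed by intermolecular chemistry: the ester α‑anion, formed in competition with the α‑alkoxy lateral anion, may condense with a second molecule, or ethoxide and amide may add to the pyranone before the ring closes. The fallback removes the competing acidic site. Setting out from 12, LiOH in THF–H2O at 0 °C should give 3‑{6‑[2,5‑bis(benzyloxy)‑4‑methoxyphenyl]‑5‑methoxy‑2‑(methoxymethyl)‑4‑oxo‑4H‑pyran‑3‑yl}propanoic acid F1. Amide coupling (EDC·HCl, MeNH(OMe)·HCl, i‑Pr2NEt, CH2Cl2) should give 3‑{6‑[2,5‑bis(benzyloxy)‑4‑methoxyphenyl]‑5‑methoxy‑2‑(methoxymethyl)‑4‑oxo‑4H‑pyran‑3‑yl}‑N‑methoxy‑N‑methylpropanamide F2. Its α‑hydrogens are far less acidic than those of an ester, and its chelated tetrahedral adduct does not release a nucleophile until work‑up. Treatment of F2 with LiN(SiMe3)2 in THF and acidic quench returns to the route at 13.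

**Step 4.** The most likely failure is loss of site selectivity: the bromide of 4 is a vinylogous acyl bromide and may undergo oxidative addition in competition with the iodide, giving mixtures and double alkylation. The fallback turns that reactivity into the basis of the selectivity. Setting out from 3, NBS in CF3CO2H should give 2,5‑dibromo‑3‑methoxy‑6‑(methoxymethyl)‑4H‑pyran‑4‑one F3. The arylzinc chloride 11 (1.0 equiv, Pd(PPh3)4, THF, rt) should couple first at the electron‑poor bromide next to the ring oxygen and give 2‑[2,5‑bis(benzyloxy)‑4‑methoxyphenyl]‑5‑bromo‑3‑methoxy‑6‑(methoxymethyl)‑4H‑pyran‑4‑one F4. Negishi coupling of the remaining bromide with 5 (Pd(OAc)2, SPhos, THF, 50 °C) returns to the route at 12. This replaces steps 3, 4 and 7 by three steps and also avoids the iodination.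

**Step 2.** The most likely failure is incomplete etherification of the primary alcohol under the heterogeneous conditions, or, if stronger base is used to force it, displacement of the activated bromide by alkoxide. The fallback installs the side‑chain ether before the bromide exists. Setting out from 1, SOCl2 should give 2‑(chloromethyl)‑5‑hydroxy‑4H‑pyran‑4‑one F5; NaOMe in MeOH at reflux should give 5‑hydroxy‑2‑(methoxymethyl)‑4H‑pyran‑4‑one F6; NBS in THF–H2O should give 2‑bromo‑3‑hydroxy‑6‑(methoxymethyl)‑4H‑pyran‑4‑one F7; and MeI with K2CO3 in acetone, a non‑nucleophilic base, returns to the route at 3.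

**Step 9.** The most likely failure is oxidation of the wrong part of the molecule: electron transfer from the trialkoxyarene of ring B to the quinone, with oxidative loss of a benzyl group. The fallback introduces the double bond without an oxidant strong enough to engage ring B. Setting out from 13, LiN(SiMe3)2 (2.2 equiv) and PhSeCl in THF at −78 °C should selenenylate the dianion at C6 and give racemic 2‑[2,5‑bis(benzyloxy)‑4‑methoxyphenyl]‑7‑hydroxy‑3,8‑dimethoxy‑6‑(phenylselanyl)‑5,6‑dihydro‑4H‑chromen‑4‑one F8. Oxidation at selenium with H2O2 at 0 °C and syn‑elimination, followed by tautomerization, returns to the route at 14.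

**Step 11.** The most likely failure is over‑reduction (slow saturation of the C2=C3 bond on prolonged exposure) or incomplete cleavage of the hindered C2' benzyl ether. The fallback cleaves the benzyl ethers by Lewis acid instead of hydrogen. Setting out from 15, BCl3 with pentamethylbenzene as cation scavenger in CH2Cl2 at −78 °C should remove both benzyl groups while the aryl methyl ethers survive at that temperature, arriving directly at 16 with no new intermediate.

## Further compounds

F1 | step 8 | 3‑{6‑[2,5‑bis(benzyloxy)‑4‑methoxyphenyl]‑5‑methoxy‑2‑(methoxymethyl)‑4‑oxo‑4H‑pyran‑3‑yl}propanoic acid | OC(=O)CCc1c(COC)oc(-c2cc(OCc3ccccc3)c(OC)cc2OCc2ccccc2)c(OC)c1=O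
F2 | step 8 | 3‑{6‑[2,5‑bis(benzyloxy)‑4‑methoxyphenyl]‑5‑methoxy‑2‑(methoxymethyl)‑4‑oxo‑4H‑pyran‑3‑yl}‑N‑methoxy‑N‑methylpropanamide | CON(C)C(=O)CCc1c(COC)oc(-c2cc(OCc3ccccc3)c(OC)cc2OCc2ccccc2)c(OC)c1=O
F3 | step 4 | 2,5‑dibromo‑3‑methoxy‑6‑(methoxymethyl)‑4H‑pyran‑4‑one | COCc1oc(Br)c(OC)c(=O)c1Br
F4 | step 4 | 2‑[2,5‑bis(benzyloxy)‑4‑methoxyphenyl]‑5‑bromo‑3‑methoxy‑6‑(methoxymethyl)‑4H‑pyran‑4‑one | COCc1oc(-c2cc(OCc3ccccc3)c(OC)cc2OCc2ccccc2)c(OC)c(=O)c1Br
F5 | step 2 | 2‑(chloromethyl)‑5‑hydroxy‑4H‑pyran‑4‑one | ClCc1cc(=O)c(O)co1
F6 | step 2 | 5‑hydroxy‑2‑(methoxymethyl)‑4H‑pyran‑4‑one | COCc1cc(=O)c(O)co1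
F7 | step 2 | 2‑bromo‑3‑hydroxy‑6‑(methoxymethyl)‑4H‑pyran‑4‑one | COCc1cc(=O)c(O)c(Br)o1
F8 | step 9 | 2‑[2,5‑bis(benzyloxy)‑4‑methoxyphenyl]‑7‑hydroxy‑3,8‑dimethoxy‑6‑(phenylselanyl)‑5,6‑dihydro‑4H‑chromen‑4‑one (racemic) | COC1=C(O)C([Se]c3ccccc3)Cc2c1oc(-c1cc(OCc3ccccc3)c(OC)cc1OCc1ccccc1)c(OC)c2=O
F0 | step 11 | none | none
A1 | alternative 1 | 1,4‑bis(benzyloxy)‑2‑iodo‑5‑methoxybenzene | COc1cc(OCc2ccccc2)c(I)cc1OCc1ccccc1
A2 | alternative 1 | carbon monoxide | [C-]#[O+]
A3 | alternative 1 | 1‑[3,4‑dimethoxy‑2‑(methoxymethoxy)phenyl]‑2‑methoxyethan‑1‑one | COCOc1c(C(=O)COC)ccc(OC)c1OC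
A4 | alternative 1 | 1‑[3,4‑dimethoxy‑2‑(methoxymethoxy)phenyl]‑3‑[2,5‑bis(benzyloxy)‑4‑methoxyphenyl]‑2‑methoxypropane‑1,3‑dione (racemic, labile centre) | COCOc1c(C(=O)C(OC)C(=O)c2cc(OCc3ccccc3)c(OC)cc2OCc2ccccc2)ccc(OC)c1OC
A5 | alternative 2 | 2‑ethynyl‑3,7,8‑trimethoxy‑4H‑chromen‑4‑one | C#Cc1oc2c(OC)c(OC)ccc2c(=O)c1OC
A6 | alternative 2 | tert‑butyl[(4‑methoxyfuran‑2‑yl)oxy]dimethylsilane | COc1coc(O[Si](C)(C)C(C)(C)C)c1
A7 | alternative 2 | 2‑[1‑(tert‑butyldimethylsilyloxy)‑5‑methoxy‑7‑oxabicyclo[2.2.1]hepta‑2,5‑dien‑2‑yl]‑3,7,8‑trimethoxy‑4H‑chromen‑4‑one (racemic) | COC1=CC2(O[Si](C)(C)C(C)(C)C)OC1C=C2c1oc2c(OC)c(OC)ccc2c(=O)c1OC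
A8 | alternative 2 | 2‑[2‑(tert‑butyldimethylsilyloxy)‑5‑hydroxy‑4‑methoxyphenyl]‑3,7,8‑trimethoxy‑4H‑chromen‑4‑one | COc1cc(O[Si](C)(C)C(C)(C)C)c(-c2oc3c(OC)c(OC)ccc3c(=O)c2OC)cc1O
A9 | alternative 3 | 6‑iodo‑2,3‑dimethoxyphenol | COc1ccc(I)c(O)c1OC
A10 | alternative 3 | 1,4‑bis(benzyloxy)‑2‑ethynyl‑5‑methoxybenzene | C#Cc1cc(OCc2ccccc2)c(OC)cc1OCc1ccccc1
A11 | alternative 3 | 2‑[2,5‑bis(benzyloxy)‑4‑methoxyphenyl]‑7,8‑dimethoxy‑4H‑chromen‑4‑one | COc1cc(OCc2ccccc2)c(-c2cc(=O)c3ccc(OC)c(OC)c3o2)cc1OCc1ccccc1
A12 | alternative 3 | 2‑[2,5‑bis(benzyloxy)‑4‑methoxyphenyl]‑3‑hydroxy‑7,8‑dimethoxy‑4H‑chromen‑4‑one | COc1ccc2c(c1OC)oc(-c1cc(OCc3ccccc3)c(OC)cc1OCc1ccccc1)c(O)c2=O
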